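A small charge of incoming ligand, 0.800 equiv, has to serve a starting complex that exchanges step by step, so in spring and noon you keep that ligand's account.

| flask | starting complex | incoming ligand | scavenger | remark | time |
|---|---|---|---|---|---|
| Wednesday's | 0.10 M | 0.80 equiv | 0.54 equiv | run made earlier |  |
| Tuesday's | 0.10 M | 0.80 equiv | 1.2 equiv | run made earlier |  |
| Monday's | 0.050 M | 0.80 equiv | 0.80 equiv | run made earlier |  |
| spring | 0.10 M | 0.800 equiv | 0.800 equiv |  | 40 min |
| noon | 0.10 M | 0.800 equiv | 0.800 equiv |  | 20 min |

| run | time / min | starting complex / % | complex with three exchanged / % | complex with one exchanged / % | complex with two exchanged / % |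
|---|---|---|---|---|---|
| Wednesday's | 4.00 | 64.6 | 0.7 | 24.9 | 7.5 |
| Wednesday's | 8.00 | 52.4 | 0.9 | 27.9 | 12.4 |
| Wednesday's | 12.0 | 47.5 | 1.5 | 29.0 | 15.7 |
| Wednesday's | 15.0 | 44.1 | 2.8 | 29.4 | 16.7 |
| Wednesday's | 20.0 | 41.1 | 3.1 | 29.7 | 18.0 |
| Wednesday's | 25.0 | 39.3 | 3.2 | 29.5 | 19.1 |
| Tuesday's | 1.50 | 80.1 | 0.2 | 15.7 | 2.2 |
| Tuesday's | 5.00 | 60.0 | 0.6 | 26.4 | 9.6 |
| Tuesday's | 8.00 | 51.8 | 1.2 | 28.7 | 13.2 |
| Tuesday's | 12.0 | 45.9 | 2.2 | 29.3 | 16.1 |
| Tuesday's | 20.0 | 39.6 | 3.0 | 28.9 | 18.8 |
| Tuesday's | 25.0 | 39.0 | 3.3 | 29.2 | 20.2 |
| Monday's | 2.00 | 85.2 | 0 | 12.6 | 1.6 |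
| Monday's | 4.00 | 75.2 | 0 | 19.0 | 3.9 |
| Monday's | 6.00 | 68.1 | 0 | 22.9 | 5.9 |
| Monday's | 12.0 | 55.6 | 0.9 | 27.4 | 11.8 |
| Monday's | 25.0 | 43.9 | 2.2 | 29.7 | 17.2 |

(readings scatter by 0.3 percentage points)

* which of these there is most of at the end, counted by the starting complex in it, spring (complex with three exchanged / complex with two exchanged / starting complex / complex with one exchanged)
* which of these there is most of at the end, counted by the starting complex in it, noon (complex with three exchanged / complex with two exchanged / starting complex / complex with one exchanged)
* amount of the one of these that there is most of at the end, in percent of the starting complex charged, spring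
* amount of the one of these that there is most of at the end, in percent of the starting complex charged, noon

- the analysis behind the earlier runs scatters by 0.3 percentage points, standard deviation

Tuesday's last reading gives 79.5 %. This is the exchange count: [complex with one exchanged] + 2[complex with two exchanged] + 3[complex with three exchanged], in percent of the starting complex charged. Each exchange should cost one incoming ligand, the limiting reagent, so the charge of 0.80 equiv is the ceiling of the count.

Tuesday's starting complex leads the complex with one exchanged by 9.8 percentage points. Levelling them by exchange costs 4.9 points of count, and you can see how little room is left. But the four complexes sum to 91.7 %, so a slow loss exists. I commit to starting complex ahead in both flasks, noon near Tuesday's 39.6 % and spring lower.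

The forecast says starting complex at 37 % in spring (34.5 % to 38.8 %) and starting complex at 40.2 % at noon (39.2 % to 41.2 %), since “the starting complex stays well ahead of the complex with one exchanged”.

The flasks give starting complex at 35.1 % in spring and starting complex at 40.6 % at noon.

    starting complex + incoming ligand → leaving ligand + complex with one exchanged (k = 0.0360 /M/s)
    complex with one exchanged + incoming ligand → leaving ligand + complex with two exchanged (k = 0.0490 /M/s)
    complex with two exchanged + incoming ligand → leaving ligand + complex with three exchanged (k = 0.0180 /M/s)
    leaving ligand + incoming ligand ⇌ idle adduct, settled at all times (K = 20.0 /M)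
    scavenger + leaving ligand → scavenged by-product (k = 0.0410 /M/s)
    2 starting complex → homo dimer (k = 0.00110 /M/s)

Spring's count is 79.8 % beside Tuesday's 79.5 %, with 0.25 % of its incoming ligand free, so the ligand is spent there. Spring's starting complex stands 5.5 points below noon's because spring runs longer, and without the conversion of 2 starting complex into homo dimer that gap is 1.7 points. Charge 1.40 equiv at noon instead and the count reaches 125 %, and complex with two exchanged leads at 33.7 %, with starting complex at 24.3 %.

The numbers in the tables come from a simulation on assumed constants; the scatter is artificial.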